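**Retrosynthetic overview**
1. The benzene ring and the δ-lactone are formed in one pot from an open 9-hydroxy-3,7-dioxo-5-enoate chain (11): C2→C7 aldol/aromatisation, then lactonisation by the C9 alkoxide. This parallels the polyketide pathway, where the carbinol is set on the chain before cyclisation.
2. Chain 11 comes from an acetoacetate (diketide) equivalent 9 and the (R)-dihydropyranone 8, a masked 5-hydroxy-3-oxo-aldehyde whose ring oxygen becomes the lactone oxygen.
3. Pyranone 8 comes from a catalytic asymmetric hetero-Diels–Alder reaction of dienal 5 with Danishefsky's diene 6; this sets the only stereocentre.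
4. Dienal 5 comes from tetradecanal 1 and the C4 unit 2.
5. Ring order: pyranone (temporary), then benzene ring, then lactone.

Assumption: (R)-BINOL–Ti(IV) delivers the (R)-carbinol from the enal, as it does with benzaldehyde-type aldehydes; if the measured sense is opposite, (S)-BINOL is used with nothing else changed.

**Step 1**
Reactants: 1 tetradecanal; 2 (Z)-1-methoxybut-1-en-3-yne
Product: 3 (Z)-1-methoxyoctadec-1-en-3-yn-5-ol (racemic)
Conditions: 2 (1.2 equiv), n-BuLi, THF, −78 °C; then 1, −78 → 0 °C; H2O quench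
Reagents that add atoms: none
Why: Lithium acetylide 1,2-addition to an aldehyde; the carbinol centre is racemic and is removed in step 2.

**Step 2**
Reactants: 3 (Z)-1-methoxyoctadec-1-en-3-yn-5-ol
Product: 5 (2E,4E)-octadeca-2,4-dienal, via dienol ether 4 (not isolated)
Conditions: LiAlH4, THF, 0 °C → rt; then 1 M HCl, THF, 0 °C → rt
Reagents that add atoms: water, O
Why: Alkoxide-directed trans-hydroalumination of the propargylic alcohol gives the (3E)-dienol ether, and acid hydrolysis with allylic transposition (loss of the 5-OH through the methoxypentadienyl cation) gives the thermodynamic (2E,4E)-dienal.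

**Step 3**
Reactants: 5 (2E,4E)-octadeca-2,4-dienal; 6 (E)-1-methoxy-3-(trimethylsilyloxy)buta-1,3-diene (Danishefsky's diene)
Product: 8 (2R)-2-[(1E,3E)-heptadeca-1,3-dien-1-yl]-2,3-dihydro-4H-pyran-4-one, via Mukaiyama aldol adduct 7 (not isolated)
Conditions: (R)-BINOL (20 mol %), Ti(OiPr)4 (10 mol %), 4 Å MS, Et2O, −20 °C; then TFA, CH2Cl2, 0 °C
Reagents that add atoms: none
Why: Keck-type BINOL–Ti catalysed formal hetero-Diels–Alder reaction (enantioselective Mukaiyama aldol at C=O, then acid-induced oxa-Michael cyclisation with loss of MeOH); the catalyst's facial control on the aldehyde sets the (R) centre.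

**Step 4**
Reactants: 8 (2R)-2-[(1E,3E)-heptadeca-1,3-dien-1-yl]-2,3-dihydro-4H-pyran-4-one; 9 1-methoxy-1,3-bis(trimethylsilyloxy)buta-1,3-diene (Chan's diene)
Product: 13 (3R)-3-[(1E,3E)-heptadeca-1,3-dien-1-yl]-8-hydroxy-3,4-dihydro-1H-isochromen-1-one, via bis-silyl Michael adduct 10 (not isolated), via ring-opened keto ester 11 (not isolated), via hydroxy salicylate 12 (not isolated)
Conditions: 8 + 9 (1.5 equiv), CH2Cl2, −78 °C, TMSOTf (1.1 equiv); then KOtBu (5 equiv), THF, −78 → 0 °C; MeOH, rt; AcOH quench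
Reagents that add atoms: none
Why: Proposed new method: TMSOTf O-silylates the vinylogous ester of 8 to a 4-silyloxy oxocarbenium ion that the terminal carbon of 9 attacks at C6 (Mukaiyama–Michael, known for dihydropyranones and chromones), leaving the regiodefined Δ4,5 silyl enol ether 10; KOtBu cleaves it to the one enolate that can only expel the ring oxygen from C6 (E1cB retro-oxa-Michael), so the C–O bond at the stereocentre is never broken and the (R)-alkoxide is released on chain 11; the doubly activated C4–H2 of 11 is deprotonated to a dienolate that equilibrates the 5,6-alkene to Z, closes C2→C7 (intramolecular aldol), loses water to salicylate 12 and is lactonised by the alkoxide; the closest known reaction types are the domino retro-oxa-Michael/aldol/lactonisation of 2-(3-alkoxycarbonyl-2-oxopropyl)chroman-4-ones to 7-hydroxybenzo[c]chromen-6-ones and the Chan–Brownbridge [3+3] salicylate synthesis.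

**Compound list**
1 | tetradecanal | CCCCCCCCCCCCCC=O | starting material
2 | (Z)-1-methoxybut-1-en-3-yne | C#C/C=C\OC | starting material
3 | (Z)-1-methoxyoctadec-1-en-3-yn-5-ol (racemic) | CCCCCCCCCCCCCC(O)C#C/C=C\OC | intermediate
4 | (1Z,3E)-1-methoxyoctadeca-1,3-dien-5-ol | CCCCCCCCCCCCCC(O)/C=C/C=C\OC | intermediate (not isolated)
5 | (2E,4E)-octadeca-2,4-dienal | CCCCCCCCCCCCC/C=C/C=C/C=O | intermediate
6 | (E)-1-methoxy-3-(trimethylsilyloxy)buta-1,3-diene | CO/C=C/C(=C)O[Si](C)(C)C | starting material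
7 | (5R,1E,6E,8E)-1-methoxy-5-(trimethylsilyloxy)docosa-1,6,8-trien-3-one | CCCCCCCCCCCCC/C=C/C=C/[C@@H](CC(=O)/C=C/OC)O[Si](C)(C)C | intermediate (not isolated)
8 | (2R)-2-[(1E,3E)-heptadeca-1,3-dien-1-yl]-2,3-dihydro-4H-pyran-4-one | CCCCCCCCCCCCC/C=C/C=C/[C@H]1CC(=O)C=CO1 | intermediate
9 | 1-methoxy-1,3-bis(trimethylsilyloxy)buta-1,3-diene | COC(O[Si](C)(C)C)=CC(=C)O[Si](C)(C)C | starting material
10 | methyl 4-[(2S,6R)-6-[(1E,3E)-heptadeca-1,3-dien-1-yl]-4-(trimethylsilyloxy)-5,6-dihydro-2H-pyran-2-yl]-3-(trimethylsilyloxy)but-2-enoate (2,6-trans expected; new centre and enoate geometry are lost later) | CCCCCCCCCCCCC/C=C/C=C/[C@H]1CC(O[Si](C)(C)C)=C[C@H](CC(O[Si](C)(C)C)=CC(=O)OC)O1 | intermediate (not isolated)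
11 | methyl (5Z,9R,10E,12E)-9-hydroxy-3,7-dioxohexacosa-5,10,12-trienoate (present as potassium enolate/alkoxide; 5E/5Z interconvert) | COC(=O)CC(=O)C/C=C\C(=O)C[C@@H](O)/C=C/C=C/CCCCCCCCCCCCC | intermediate (not isolated)
12 | methyl 2-hydroxy-6-[(2R,3E,5E)-2-hydroxynonadeca-3,5-dien-1-yl]benzoate | COC(=O)c1c(O)cccc1C[C@@H](O)/C=C/C=C/CCCCCCCCCCCCC | intermediate (not isolated)
13 | (3R)-3-[(1E,3E)-heptadeca-1,3-dien-1-yl]-8-hydroxy-3,4-dihydro-1H-isochromen-1-one | CCCCCCCCCCCCC/C=C/C=C/[C@H]1Cc2cccc(O)c2C(=O)O1 | target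

**Totals**
Total step count: 4. Longest linear sequence: 4 (1 → 3 → 5 → 8 → 13).

**Three steps most likely to fail**

Step 4 (ring transformation). Risks: enolate equilibration to the C3 side would open the ring at the stereocentre (trienone, loss of configuration); retro-aldol of the β-alkoxide ketone; ionisation of the dienylic C–O bond under TMSOTf. The fallback sets out from 5 and comes back at 13, replacing the ring transformation by a stepwise [3+3] benzannulation on the open-chain aldol. The BINOL–Ti aldol of 5 with 6 is worked up without TFA and the silyl ether is cleaved with K2CO3/MeOH at 0 °C to give (5R,1E,6E,8E)-5-hydroxy-1-methoxydocosa-1,6,8-trien-3-one F1. TBSCl/imidazole gives (5R,1E,6E,8E)-5-(tert-butyldimethylsilyloxy)-1-methoxydocosa-1,6,8-trien-3-one F2. TiCl4-mediated Chan–Brownbridge cycloaromatisation of F2 with 9 (CH2Cl2, −78 °C) gives methyl 2-hydroxy-6-[(2R,3E,5E)-2-(tert-butyldimethylsilyloxy)nonadeca-3,5-dien-1-yl]benzoate F3. TBAF in THF frees the alkoxide, which closes onto the ortho ester to give 13.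

Step 3 (asymmetric hetero-Diels–Alder). Risks: modest ee with a dienal; partial ionisation of the dienylic carbinol during the TFA cyclisation. The fallback sets out from 5 and comes back at 8, using auxiliary control and a different ring closure. A titanium-mediated acetate aldol of 5 with N-acetyl-(4S)-4-isopropyl-1,3-thiazolidine-2-thione (TiCl4, iPr2NEt, CH2Cl2, −78 °C) gives 1-[(4S)-4-isopropyl-2-thioxo-1,3-thiazolidin-3-yl]-(3R,4E,6E)-3-hydroxyicosa-4,6-dien-1-one F4. The (3R) sense is expected from the chelated enolate; the diastereomers are separable on silica and the (4R) auxiliary is equally available. MeNHOMe·HCl/imidazole gives (3R,4E,6E)-3-hydroxy-N-methoxy-N-methylicosa-4,6-dienamide F5. Ethynylmagnesium bromide (3 equiv, THF, 0 °C) gives (5R,6E,8E)-5-hydroxydocosa-6,8-dien-1-yn-3-one F6. A 6-endo-dig oxa-Michael cyclisation (cat. Ph3PAuCl/AgOTf, CH2Cl2) then gives 8.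

Step 2 (reduction/hydrolysis to the dienal). Risks: over-reduction, 2Z/2E mixtures, acid sensitivity of the dienal. The fallback sets out from 1 and comes back at 5. A vinylogous Horner–Wadsworth–Emmons reaction of 1 with triethyl 4-phosphonocrotonate (LiHMDS, THF, −78 → 0 °C) gives ethyl (2E,4E)-octadeca-2,4-dienoate F7. DIBAL-H (CH2Cl2, −78 °C) gives (2E,4E)-octadeca-2,4-dien-1-ol F8. MnO2 (CH2Cl2, rt) gives 5.

**Further compounds**
F1 | step 4 | (5R,1E,6E,8E)-5-hydroxy-1-methoxydocosa-1,6,8-trien-3-one | CCCCCCCCCCCCC/C=C/C=C/[C@H](O)CC(=O)/C=C/OC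
F2 | step 4 | (5R,1E,6E,8E)-5-(tert-butyldimethylsilyloxy)-1-methoxydocosa-1,6,8-trien-3-one | CCCCCCCCCCCCC/C=C/C=C/[C@H](O[Si](C)(C)C(C)(C)C)CC(=O)/C=C/OC
F3 | step 4 | methyl 2-hydroxy-6-[(2R,3E,5E)-2-(tert-butyldimethylsilyloxy)nonadeca-3,5-dien-1-yl]benzoate | COC(=O)c1c(O)cccc1C[C@@H](O[Si](C)(C)C(C)(C)C)/C=C/C=C/CCCCCCCCCCCCC
F4 | step 3 | 1-[(4S)-4-isopropyl-2-thioxo-1,3-thiazolidin-3-yl]-(3R,4E,6E)-3-hydroxyicosa-4,6-dien-1-one | CCCCCCCCCCCCC/C=C/C=C/[C@H](O)CC(=O)N1[C@@H](C(C)C)CSC1=S
F5 | step 3 | (3R,4E,6E)-3-hydroxy-N-methoxy-N-methylicosa-4,6-dienamide | CCCCCCCCCCCCC/C=C/C=C/[C@H](O)CC(=O)N(C)OC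
F6 | step 3 | (5R,6E,8E)-5-hydroxydocosa-6,8-dien-1-yn-3-one | CCCCCCCCCCCCC/C=C/C=C/[C@H](O)CC(=O)C#C
F7 | step 2 | ethyl (2E,4E)-octadeca-2,4-dienoate | CCCCCCCCCCCCC/C=C/C=C/C(=O)OCC
F8 | step 2 | (2E,4E)-octadeca-2,4-dien-1-ol | CCCCCCCCCCCCC/C=C/C=C/CO
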